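**Retrosynthetic overview**
1. Target 21 ⇐ tetra-O-benzyl diarylalkyne 20: one hydrogenation turns C≡C into CH2CH2 and frees the four phenols.
2. 20 ⇐ ring A iodide 16 + trimethylsilylacetylene 17 + ring B bromide 14. The strategy rests on the unbranched two-carbon bridge from ring A C1 (para to its OH) to ring B C1' (para to the diarylmethane CH2, flanked by C2'–H and C6'–H), so both aryl–C bonds are made on one acetylene.
3. 14 ⇐ benzhydrol 13 ⇐ ring C–D aryllithium (from iodide 11) + ring B aldehyde 3; 3 comes from 4-bromo-2,6-difluorobenzaldehyde by two fluoride displacements.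
4. 11 ⇐ methyl orsellinate: 4-O-benzylation, 2-O-methylation, lateral lithiation/benzylation (ring D), saponification, iododecarboxylation (the ester carbon marks the bridge position on ring C).
5. No ring is formed; all four benzene rings are bought.

Key step: step 11

Remark: the target has no stereocentre and is achiral, so no enantiocontrol is needed; benzhydrol 13 is formed as a racemate and its carbinol centre is removed in step 9.

**Route**

Step 1
Reactants: 1 4-bromo-2,6-difluorobenzaldehyde
Product: 2 2-(benzyloxy)-4-bromo-6-fluorobenzaldehyde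
Conditions: BnOH (1.0 equiv), NaH (1.0 equiv), THF, 0 °C; then 1, 0 °C to rt
Reagents that add atoms: benzyl alcohol, OCc1ccccc1
Why: Nucleophilic aromatic substitution in which the formyl group activates both ortho fluorides and the first alkoxy group deactivates the ring, so one equivalent of benzyloxide should stop at monosubstitution, with fluoride leaving far faster than the para bromide.

Step 2
Reactants: 2 2-(benzyloxy)-4-bromo-6-fluorobenzaldehyde
Product: 3 2-(benzyloxy)-4-bromo-6-methoxybenzaldehyde
Conditions: NaOMe (2 equiv), MeOH/THF, 60 °C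
Reagents that add atoms: sodium methoxide, [Na+].[O-]C
Why: Second nucleophilic aromatic substitution of the remaining ortho fluoride by the small methoxide nucleophile; the benzyl ether and the bromide are not displaced.

Step 3
Reactants: 4 methyl orsellinate (methyl 2,4-dihydroxy-6-methylbenzoate)
Product: 5 methyl 4-(benzyloxy)-2-hydroxy-6-methylbenzoate
Conditions: BnBr (1.05 equiv), K2CO3, acetone, reflux
Reagents that add atoms: benzyl bromide, BrCc1ccccc1
Why: Williamson etherification that should be selective for the 4-OH, because the 2-OH is hydrogen-bonded to the ester carbonyl and is less acidic and less nucleophilic.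

Step 4
Reactants: 5 methyl 4-(benzyloxy)-2-hydroxy-6-methylbenzoate
Product: 6 methyl 4-(benzyloxy)-2-methoxy-6-methylbenzoate
Conditions: MeI (excess), K2CO3, DMF, 50 °C
Reagents that add atoms: iodomethane, CI
Why: Williamson methylation of the remaining chelated phenol under more forcing conditions in a dipolar solvent.

Step 5
Reactants: 6 methyl 4-(benzyloxy)-2-methoxy-6-methylbenzoate; 7 3-(benzyloxy)benzyl bromide
Product: 9 methyl 4-(benzyloxy)-2-{2-[3-(benzyloxy)phenyl]ethyl}-6-methoxybenzoate, via the benzylic lithium species 8 (not isolated)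
Conditions: LDA (1.1 equiv), THF, −78 °C; then 7, −78 °C to rt
Reagents that add atoms: none
Why: Lateral lithiation of the ortho-toluate, whose benzylic anion is stabilised by the ortho ester, followed by SN2 alkylation with the benzylic bromide; the di-ortho-substituted ester is too hindered for fast self-condensation.

Step 6
Reactants: 9 methyl 4-(benzyloxy)-2-{2-[3-(benzyloxy)phenyl]ethyl}-6-methoxybenzoate
Product: 10 4-(benzyloxy)-2-{2-[3-(benzyloxy)phenyl]ethyl}-6-methoxybenzoic acid
Conditions: KOH (10 equiv), DMSO/H2O 4:1, 100 °C; then 1 M HCl, 0 °C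
Reagents that add atoms: potassium hydroxide, [K+].[OH-]
Why: Saponification of a di-ortho-substituted methyl ester needs hot hydroxide in a dipolar solvent, to which the aryl benzyl and methyl ethers are inert; cold acidification limits protodecarboxylation.

Step 7
Reactants: 10 4-(benzyloxy)-2-{2-[3-(benzyloxy)phenyl]ethyl}-6-methoxybenzoic acid
Product: 11 5-(benzyloxy)-1-{2-[3-(benzyloxy)phenyl]ethyl}-2-iodo-3-methoxybenzene
Conditions: I2 (3 equiv), K3PO4 (1 equiv), MeCN, 100 °C, sealed tube; aq. Na2S2O3
Reagents that add atoms: iodine, II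
Why: Transition-metal-free decarboxylative iodination of an electron-rich ortho-alkoxybenzoate, in which iodine attacks the ipso carbon (ortho and para to the two alkoxy groups, carboxylate twisted out of plane) and CO2 is lost.

Step 8
Reactants: 11 5-(benzyloxy)-1-{2-[3-(benzyloxy)phenyl]ethyl}-2-iodo-3-methoxybenzene; 3 2-(benzyloxy)-4-bromo-6-methoxybenzaldehyde
Product: 13 racemic [2-(benzyloxy)-4-bromo-6-methoxyphenyl](4-(benzyloxy)-2-{2-[3-(benzyloxy)phenyl]ethyl}-6-methoxyphenyl)methanol, via the ring C aryllithium 12 (not isolated)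
Conditions: n-BuLi (1.05 equiv), THF, −78 °C; then 3, −78 to −20 °C; then aq. NH4Cl
Reagents that add atoms: none
Why: Iodine–lithium exchange followed by 1,2-addition to the non-enolisable aldehyde, which should be faster at −78 °C than exchange with the aryl bromide of 3; the carbinol centre forms as a racemate and is removed in step 9.

Step 9
Reactants: 13 racemic diarylmethanol
Product: 14 1-(benzyloxy)-2-[(4-(benzyloxy)-2-{2-[3-(benzyloxy)phenyl]ethyl}-6-methoxyphenyl)methyl]-5-bromo-3-methoxybenzene
Conditions: Et3SiH (5 equiv), TFA (5 equiv), CH2Cl2, −20 to 0 °C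
Reagents that add atoms: none
Why: Ionic hydrogenation (Kursanov–Parnes) in which acid ionises the doubly alkoxy-stabilised benzhydrol and excess silane should deliver hydride to the cation faster than ring D can trap it; brief exposure below 0 °C should leave the benzyl ethers intact.

Step 10
Reactants: 15 4-iodo-2-methoxyphenol
Product: 16 1-(benzyloxy)-4-iodo-2-methoxybenzene
Conditions: BnBr, K2CO3, DMF, rt
Reagents that add atoms: benzyl bromide, BrCc1ccccc1
Why: Williamson benzylation of the phenol; the aryl iodide is inert under these conditions.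

Step 11
Reactants: 16 1-(benzyloxy)-4-iodo-2-methoxybenzene; 17 trimethylsilylacetylene; 14 ring B bromide of the diarylmethane core
Product: 20 1-(benzyloxy)-2-[(4-(benzyloxy)-2-{2-[3-(benzyloxy)phenyl]ethyl}-6-methoxyphenyl)methyl]-5-{[4-(benzyloxy)-3-methoxyphenyl]ethynyl}-3-methoxybenzene, via the arylethynyl(trimethyl)silane 18 (not isolated), via the terminal arylacetylene 19 (not isolated)
Conditions: 16 (1.2 equiv), 17 (1.3 equiv), PdCl2(PPh3)2 (5 mol%), CuI (10 mol%), Et3N, degassed DMF, rt; argon sparge; then 14 (1.0 equiv), MeOH, K2CO3 (0.3 equiv), 70 °C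
Reagents that add atoms: none
Why: Pd(0) inserts into the C–I bond of 16 at room temperature, the copper acetylide of 17 transmetalates and reductive elimination gives 18; carbonate-catalysed methanolysis of the C–Si bond then releases 19 slowly, and a second Pd/Cu cycle with the C–Br bond of 14 at 70 °C forms the second aryl–alkyne bond. The closest known reaction type is the one-pot sila-Sonogashira sequence (Sonogashira coupling, in situ desilylation, Sonogashira coupling) for unsymmetrical diarylacetylenes. No ring is closed and no stereocentre is formed. The step needs the two arylations to occur in order: the silyl group blocks the second alkyne terminus during the first coupling, the more reactive iodide 16 is consumed before 14 and methanol are added, and excess 17 is purged so that free acetylene cannot bridge two molecules of 14. The bromide of 14 lies meta to both ring B alkoxy groups and between two ring hydrogens, so it is neither conjugatively deactivated nor shielded by the crowded diarylmethane. Slow release of 19 under rigorously degassed conditions should keep oxidative alkyne dimerisation low.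

Step 12
Reactants: 20 tetra-O-benzyl diarylalkyne
Product: 21 4-(2-{3-hydroxy-4-[(4-hydroxy-2-[2-(3-hydroxyphenyl)ethyl]-6-methoxyphenyl)methyl]-5-methoxyphenyl}ethyl)-2-methoxyphenol (target)
Conditions: H2 (1–3 atm), 10% Pd/C, THF/MeOH 1:1, rt
Reagents that add atoms: none
Why: Heterogeneous catalytic hydrogenation should saturate the diarylalkyne to the ethylene bridge and hydrogenolyse the four benzyl ethers in one operation, leaving aryl methyl ethers and the diarylmethane untouched; there is no stereocentre to set.

**Compound list**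
1 | 4-bromo-2,6-difluorobenzaldehyde | O=Cc1c(F)cc(Br)cc1F | starting material
2 | 2-(benzyloxy)-4-bromo-6-fluorobenzaldehyde | O=Cc1c(F)cc(Br)cc1OCc1ccccc1 | intermediate
3 | 2-(benzyloxy)-4-bromo-6-methoxybenzaldehyde | COc1cc(Br)cc(OCc2ccccc2)c1C=O | intermediate
4 | methyl orsellinate | COC(=O)c1c(C)cc(O)cc1O | starting material
5 | methyl 4-(benzyloxy)-2-hydroxy-6-methylbenzoate | COC(=O)c1c(C)cc(OCc2ccccc2)cc1O | intermediate
6 | methyl 4-(benzyloxy)-2-methoxy-6-methylbenzoate | COC(=O)c1c(C)cc(OCc2ccccc2)cc1OC | intermediate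
7 | 3-(benzyloxy)benzyl bromide | BrCc1cccc(OCc2ccccc2)c1 | starting material
8 | [5-(benzyloxy)-3-methoxy-2-(methoxycarbonyl)benzyl]lithium (not isolated) | [Li]Cc1cc(OCc2ccccc2)cc(OC)c1C(=O)OC | intermediate
9 | methyl 4-(benzyloxy)-2-{2-[3-(benzyloxy)phenyl]ethyl}-6-methoxybenzoate | COC(=O)c1c(CCc2cccc(OCc3ccccc3)c2)cc(OCc2ccccc2)cc1OC | intermediate
10 | 4-(benzyloxy)-2-{2-[3-(benzyloxy)phenyl]ethyl}-6-methoxybenzoic acid | OC(=O)c1c(CCc2cccc(OCc3ccccc3)c2)cc(OCc2ccccc2)cc1OC | intermediate
11 | 5-(benzyloxy)-1-{2-[3-(benzyloxy)phenyl]ethyl}-2-iodo-3-methoxybenzene | COc1cc(OCc2ccccc2)cc(CCc2cccc(OCc3ccccc3)c2)c1I | intermediate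
12 | (4-(benzyloxy)-2-{2-[3-(benzyloxy)phenyl]ethyl}-6-methoxyphenyl)lithium (not isolated) | [Li]c1c(OC)cc(OCc2ccccc2)cc1CCc1cccc(OCc2ccccc2)c1 | intermediate
13 | racemic [2-(benzyloxy)-4-bromo-6-methoxyphenyl](4-(benzyloxy)-2-{2-[3-(benzyloxy)phenyl]ethyl}-6-methoxyphenyl)methanol | COc1cc(Br)cc(OCc2ccccc2)c1C(O)c1c(CCc2cccc(OCc3ccccc3)c2)cc(OCc2ccccc2)cc1OC | intermediate
14 | 1-(benzyloxy)-2-[(4-(benzyloxy)-2-{2-[3-(benzyloxy)phenyl]ethyl}-6-methoxyphenyl)methyl]-5-bromo-3-methoxybenzene | COc1cc(Br)cc(OCc2ccccc2)c1Cc1c(CCc2cccc(OCc3ccccc3)c2)cc(OCc2ccccc2)cc1OC | intermediate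
15 | 4-iodo-2-methoxyphenol | COc1cc(I)ccc1O | starting material
16 | 1-(benzyloxy)-4-iodo-2-methoxybenzene | COc1cc(I)ccc1OCc1ccccc1 | intermediate
17 | trimethylsilylacetylene | C#C[Si](C)(C)C | starting material
18 | {[4-(benzyloxy)-3-methoxyphenyl]ethynyl}trimethylsilane (not isolated) | COc1cc(C#C[Si](C)(C)C)ccc1OCc1ccccc1 | intermediate
19 | 1-(benzyloxy)-4-ethynyl-2-methoxybenzene (not isolated) | COc1cc(C#C)ccc1OCc1ccccc1 | intermediate
20 | tetra-O-benzyl diarylalkyne | COc1cc(C#Cc2cc(OCc3ccccc3)c(Cc3c(CCc4cccc(OCc5ccccc5)c4)cc(OCc4ccccc4)cc3OC)c(OC)c2)ccc1OCc1ccccc1 | intermediate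
21 | CNP0078999.0 | COc1cc(CCc2cc(O)c(Cc3c(CCc4cccc(O)c4)cc(O)cc3OC)c(OC)c2)ccc1O | target

**Step count**
Total: 12 steps. Longest linear sequence: 9 steps (methyl orsellinate 4 to target 21: steps 3–9, 11, 12).

**Steps most likely to fail and fallbacks**

Step 11. The released terminal alkyne may dimerise oxidatively, oxidative addition into the bromide may stall, or residual iodide may be arylated twice to a symmetrical diarylalkyne, all of which waste the advanced bromide. The fallback replaces the acetylene linchpin by an alkene and sets out from 16 and 14. Suzuki–Miyaura vinylation of 16 (vinylboronic acid pinacol ester, PdCl2(dppf), K2CO3, dioxane/H2O, 80 °C) should give 1-(benzyloxy)-2-methoxy-4-vinylbenzene F1. Heck coupling of F1 with 14 (Pd(OAc)2, P(o-tol)3, Et3N, DMF, 100 °C) should give the (E)-tetra-O-benzyl stilbene F2. Hydrogenation of F2 under the conditions of step 12 saturates the alkene and removes the benzyl groups, so the fallback comes back to the route at target 21.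

Step 7. Protodecarboxylation, or iodination at the free ring C positions between and beside the alkoxy groups, may compete with ipso attack. The fallback sets out from acid 10 and uses a Curtius–Sandmeyer sequence. Diphenylphosphoryl azide and Et3N in t-BuOH at 85 °C should convert 10 through the acyl azide F3 and the aryl isocyanate F4 into the tert-butyl carbamate F5. HCl in dioxane at rt should release the aniline F6. Diazotisation with NaNO2 and p-TsOH in MeCN/H2O should give the arenediazonium tosylate F7, which with KI should give iodide 11, where the route is rejoined.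

Step 5. Proton transfer to the benzylic bromide, electron-transfer homocoupling of 7, dialkylation or self-condensation of the toluate anion may lower conversion. The fallback sets out from 6 and traps the same anion 8 with an aldehyde instead of a halide. Addition of 8 to commercial 3-(benzyloxy)benzaldehyde (THF, −78 °C to rt) with lactonisation should give the racemic dihydroisocoumarin F8. KOt-Bu in DMSO should open F8 by elimination to the (E)-stilbene-2-carboxylic acid F9. Diimide reduction (TsNHNH2, NaOAc, DME/H2O, reflux) should saturate the alkene without touching the benzyl ethers and give acid 10, where the route is rejoined; step 6 is then not needed.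

**Further compounds**
F1 | step 11 | 1-(benzyloxy)-2-methoxy-4-vinylbenzene | COc1cc(C=C)ccc1OCc1ccccc1
F2 | step 11 | (E)-tetra-O-benzyl stilbene | COc1cc(/C=C/c2cc(OCc3ccccc3)c(Cc3c(CCc4cccc(OCc5ccccc5)c4)cc(OCc4ccccc4)cc3OC)c(OC)c2)ccc1OCc1ccccc1
F3 | step 7 | 4-(benzyloxy)-2-{2-[3-(benzyloxy)phenyl]ethyl}-6-methoxybenzoyl azide | [N-]=[N+]=NC(=O)c1c(OC)cc(OCc2ccccc2)cc1CCc1cccc(OCc2ccccc2)c1
F4 | step 7 | 5-(benzyloxy)-1-{2-[3-(benzyloxy)phenyl]ethyl}-2-isocyanato-3-methoxybenzene | O=C=Nc1c(OC)cc(OCc2ccccc2)cc1CCc1cccc(OCc2ccccc2)c1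
F5 | step 7 | tert-butyl (4-(benzyloxy)-2-{2-[3-(benzyloxy)phenyl]ethyl}-6-methoxyphenyl)carbamate | CC(C)(C)OC(=O)Nc1c(OC)cc(OCc2ccccc2)cc1CCc1cccc(OCc2ccccc2)c1
F6 | step 7 | 4-(benzyloxy)-2-{2-[3-(benzyloxy)phenyl]ethyl}-6-methoxyaniline | Nc1c(OC)cc(OCc2ccccc2)cc1CCc1cccc(OCc2ccccc2)c1
F7 | step 7 | 4-(benzyloxy)-2-{2-[3-(benzyloxy)phenyl]ethyl}-6-methoxybenzenediazonium tosylate | N#[N+]c1c(OC)cc(OCc2ccccc2)cc1CCc1cccc(OCc2ccccc2)c1.Cc1ccc(S(=O)(=O)[O-])cc1
F8 | step 5 | racemic 6-(benzyloxy)-3-[3-(benzyloxy)phenyl]-8-methoxy-3,4-dihydro-1H-isochromen-1-one | COc1cc(OCc2ccccc2)cc2c1C(=O)OC(c1cccc(OCc3ccccc3)c1)C2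
F9 | step 5 | (E)-4-(benzyloxy)-2-{2-[3-(benzyloxy)phenyl]ethenyl}-6-methoxybenzoic acid | OC(=O)c1c(OC)cc(OCc2ccccc2)cc1/C=C/c1cccc(OCc2ccccc2)c1
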